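**Retrosynthetic overview**
- Agastenol is cut first at the primary 4-hydroxybenzoate (late Steglich esterification, then one global desilylation). This leaves a 2-aryl-3-hydroxymethyl-4-benzylidene tetrahydrofuran.
- The strategy rests on the C3–C4 bond of the tetrahydrofuran (O1, C2, C3, C4, C5). It ties stereocentre C3, which bears the CH2O arm, to the sp2 carbon C4 of the exocyclic benzylidene. This is the imprint of a C3 radical released from a C3–CH2 terminal epoxide and captured by an aryl alkyne hanging from O1–C5.
- The epoxy propargyl ether is built in line: O1–C5 by Williamson etherification of an (R)-aryl vinyl carbinol, the alkyne–aryl bond by Sonogashira coupling, and the epoxide by peracid oxidation of the vinyl group (epimer mixture tolerated).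
- C2 stems from a Sharpless kinetic resolution of the vanillin-derived carbinol. The three benzene rings are purchased, and the tetrahydrofuran is the only ring formed, closed at C3–C4 in the key step.

Key step: step 8

Remark (assumption on the chemistry): the target SMILES is read as (2R,3S,4E). The C2 aryl group and the C3 CH2O arm are trans on the ring, and the benzylidene aryl group lies on the C3 side of the double bond.
Abbreviation: Ar = 3-methoxy-4-(triisopropylsilyloxy)phenyl; TIPS = triisopropylsilyl.

**Step 1**
Reactants: 1 vanillin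
Product: 2 3-methoxy-4-(triisopropylsilyloxy)benzaldehyde (Ar–CHO)
Conditions: TIPSCl, imidazole, DMF, 0 °C to rt
Reagents that add atoms: triisopropylsilyl chloride (TIPSCl), CC(C)[Si](Cl)(C(C)C)C(C)C
Why: Imidazole-promoted silyl ether formation on a phenol; the hindered aryl TIPS ether is chosen because it should tolerate the Grignard reagent, NaH, amine, peracid and low-valent titanium of the later steps and still fall to fluoride at the end.

**Step 2**
Reactants: 2 3-methoxy-4-(triisopropylsilyloxy)benzaldehyde
Product: 4 rac-1-Ar-prop-2-en-1-ol, via bromomagnesium alkoxide 3 (not isolated)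
Conditions: vinylmagnesium bromide, THF, −78 to 0 °C; then aq. NH4Cl
Reagents that add atoms: vinylmagnesium bromide, C=C[Mg]Br
Why: Grignard 1,2-addition to a non-enolisable aromatic aldehyde; the carbinol carbon (future C2) is formed racemic and is resolved in the next step.

**Step 3**
Reactants: 4 rac-1-Ar-prop-2-en-1-ol
Product: 5 (R)-1-Ar-prop-2-en-1-ol
Conditions: Ti(OiPr)4 (cat.), D-(−)-DIPT (cat.), anhydrous TBHP (0.6 equiv), 4 Å MS, CH2Cl2, −20 °C; recovered alcohol separated from the epoxy alcohol by chromatography
Reagents that add atoms: none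
Why: Sharpless kinetic resolution, in which the D-(−)-DIPT catalyst should epoxidise the (S)-carbinol faster (aryl outranks vinyl in the CIP order, so the descriptors are reversed relative to alkyl vinyl carbinols), so that running past half conversion leaves the (R)-alcohol that fixes C2 of the target.

**Step 4**
Reactants: 5 (R)-1-Ar-prop-2-en-1-ol; 6 propargyl bromide
Product: 8 (R)-Ar–CH(OCH2C≡CH)–CH=CH2 (allyl propargyl ether), via sodium alkoxide 7 (not isolated)
Conditions: NaH, THF, 0 °C; then 6, Bu4NI (cat.), 0 °C to rt
Reagents that add atoms: none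
Why: Williamson ether synthesis, in which alkoxide 7 displaces bromide by SN2 at the propargylic carbon, so that O1–C5 forms without touching the C–O bond of the stereocentre.

**Step 5**
Reactants: 9 4-iodo-2-methoxyphenol
Product: 10 (4-iodo-2-methoxyphenoxy)triisopropylsilane (Ar–I)
Conditions: TIPSCl, imidazole, DMF, rt
Reagents that add atoms: triisopropylsilyl chloride (TIPSCl), CC(C)[Si](Cl)(C(C)C)C(C)C
Why: The same phenol silylation as in step 1, which removes the acidic OH before the cross-coupling and gives all phenols one common protecting group.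

**Step 6**
Reactants: 8 (R)-allyl propargyl ether; 10 Ar–I
Product: 11 (R)-Ar–CH(OCH2C≡C–Ar)–CH=CH2 (aryl alkyne 1,6-enyne)
Conditions: PdCl2(PPh3)2 (cat.), CuI (cat.), Et3N, THF, degassed, rt
Reagents that add atoms: none
Why: Sonogashira coupling of a terminal alkyne with an aryl iodide runs at room temperature under amine base, where the vinyl group, the benzylic allylic ether, both silyl ethers and the C2 centre are spectators.

**Step 7**
Reactants: 11 aryl alkyne 1,6-enyne
Product: 12 2-[(S)-(Ar)(3-Ar-prop-2-yn-1-yloxy)methyl]oxirane (both epimers at the oxirane carbon; the benzylic centre is unchanged in space and its descriptor switches only because oxiranyl outranks aryl)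
Conditions: mCPBA, NaHCO3, CH2Cl2, 0 °C to rt
Reagents that add atoms: m-chloroperbenzoic acid (mCPBA), OOC(=O)c1cccc(Cl)c1
Why: Prilezhaev epoxidation, in which the alkene should react with the peracid well ahead of the aryl alkyne, the buffer shields the acid-sensitive ether and epoxide, and no diastereocontrol is needed because the new centre is erased in step 8.

**Step 8**
Reactants: 12 epoxy propargyl ether (epimer mixture)
Product: 16 [(2R,3S,4E)-2-Ar-4-(Ar-methylidene)tetrahydrofuran-3-yl]methanol, via beta-titanoxy C3 radical 13 (not isolated), via alpha-aryl vinyl radical 14 (not isolated), via titanium alkoxide 15 (not isolated)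
Conditions: Cp2TiCl2 (2.5 equiv), Zn, THF, rt (green Cp2TiCl solution), added by syringe pump to 12 in degassed THF at high dilution, rt; then cold 1 M HCl
Reagents that add atoms: none
Why: Cp2TiCl, a trivalent titanium single-electron donor, opens the terminal epoxide at its more substituted C–O bond (Nugent–RajanBabu reductive epoxide opening) to the secondary radical 13, which attacks the tethered aryl alkyne to forge C3–C4; the resulting vinyl radical 14 is quenched to the tetravalent titanium alkoxide 15, and acid releases the primary alcohol. The closest known reaction type is the Cp2TiCl-mediated cyclisation of epoxy propargyl and epoxy allyl ethers to 3-hydroxymethyl tetrahydrofurans, which has already served for furanoid lignan frameworks. The tetrahydrofuran closes in the 5-exo-dig mode, imposed by the three-atom C2–O1–C5 tether and reinforced by the aryl group, which activates the alkyne and stabilises 14. C3 is the only new stereocentre: radical 13 is planar, so both epimers of 12 funnel into one intermediate, and the resident C2 centre controls the closure through an envelope-like transition state in which the C2 aryl group sits pseudo-equatorial and the titanoxymethyl arm turns anti to it, giving the 2,3-trans (2R,3S) ring. The alkene geometry is decided when the linear radical 14 takes a hydrogen atom from THF on the open C5 side, away from the bulky C3 arm, which swings the aryl group to the C3 side as required for the E isomer. The step also needs cyclisation to outrun reduction of 13 by a second titanium centre, which would end in loss of the titanoxy group and return of alkene 11, and this is secured by the fast closure onto an aryl alkyne together with slow addition of the reagent at high dilution.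

**Step 9**
Reactants: 17 4-hydroxybenzoic acid
Product: 18 triisopropylsilyl 4-(triisopropylsilyloxy)benzoate
Conditions: TIPSCl (2.3 equiv), imidazole, DMF, rt
Reagents that add atoms: triisopropylsilyl chloride (TIPSCl), CC(C)[Si](Cl)(C(C)C)C(C)C
Why: Exhaustive imidazole-promoted silylation covers the phenol and the acid, which avoids any selectivity problem at this stage.

**Step 10**
Reactants: 18 triisopropylsilyl 4-(triisopropylsilyloxy)benzoate
Product: 20 4-(triisopropylsilyloxy)benzoic acid, via potassium carboxylate 19 (not isolated)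
Conditions: K2CO3 (1 equiv), THF/MeOH/H2O, 0 °C to rt; then 1 M HCl to pH 4
Reagents that add atoms: none
Why: Chemoselective solvolysis at silicon, since a silyl ester (carboxylate leaving group) is far more labile to mild aqueous base than a hindered aryl TIPS ether.

**Step 11**
Reactants: 16 tetrahydrofuran alcohol; 20 4-(triisopropylsilyloxy)benzoic acid
Product: 22 [(2R,3S,4E)-2-Ar-4-(Ar-methylidene)tetrahydrofuran-3-yl]methyl 4-(triisopropylsilyloxy)benzoate (tris-TIPS agastenol), via O-acylisourea 21 (not isolated)
Conditions: DCC, DMAP (cat.), CH2Cl2, 0 °C to rt, exclusion of light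
Reagents that add atoms: none
Why: Steglich esterification, in which DMAP relays the acyl group from 21 to the unhindered primary alcohol under neutral conditions that touch neither C2, C3 nor the benzylidene geometry.

**Step 12**
Reactants: 22 tris-TIPS agastenol
Product: 23 agastenol
Conditions: Bu4NF/AcOH (1:1, 3.3 equiv each), THF, 0 °C, exclusion of light
Reagents that add atoms: none
Why: Fluoride-induced desilylation of three aryl silyl ethers, with AcOH keeping the liberated phenols protonated so that ester cleavage and quinone-methide opening of the C2–O1 bond (which would scramble C2) are avoided.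

**Compound list**
1 | vanillin | COc1cc(C=O)ccc1O | starting material
2 | 3-methoxy-4-(triisopropylsilyloxy)benzaldehyde | COc1cc(C=O)ccc1O[Si](C(C)C)(C(C)C)C(C)C | intermediate
3 | bromomagnesium alkoxide of 4 (not isolated) | COc1cc(C([O-])C=C)ccc1O[Si](C(C)C)(C(C)C)C(C)C.[Mg+2].[Br-] | intermediate
4 | rac-1-Ar-prop-2-en-1-ol | COc1cc(C(O)C=C)ccc1O[Si](C(C)C)(C(C)C)C(C)C | intermediate
5 | (R)-1-Ar-prop-2-en-1-ol | O[C@@H](c1ccc(O[Si](C(C)C)(C(C)C)C(C)C)c(OC)c1)C=C | intermediate
6 | propargyl bromide | BrCC#C | starting material
7 | sodium alkoxide of 5 (not isolated) | [Na+].[O-][C@@H](c1ccc(O[Si](C(C)C)(C(C)C)C(C)C)c(OC)c1)C=C | intermediate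
8 | (R)-Ar–CH(OCH2C≡CH)–CH=CH2 | C#CCO[C@@H](c1ccc(O[Si](C(C)C)(C(C)C)C(C)C)c(OC)c1)C=C | intermediate
9 | 4-iodo-2-methoxyphenol | COc1cc(I)ccc1O | starting material
10 | (4-iodo-2-methoxyphenoxy)triisopropylsilane | COc1cc(I)ccc1O[Si](C(C)C)(C(C)C)C(C)C | intermediate
11 | (R)-Ar–CH(OCH2C≡C–Ar)–CH=CH2 | COc1cc(C#CCO[C@@H](c2ccc(O[Si](C(C)C)(C(C)C)C(C)C)c(OC)c2)C=C)ccc1O[Si](C(C)C)(C(C)C)C(C)C | intermediate
12 | epoxy propargyl ether, both oxirane epimers | COc1cc(C#CCO[C@@H](c2ccc(O[Si](C(C)C)(C(C)C)C(C)C)c(OC)c2)C2CO2)ccc1O[Si](C(C)C)(C(C)C)C(C)C | intermediate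
13 | beta-titanoxy C3 radical (not isolated) | COc1cc(C#CCO[C@@H](c2ccc(O[Si](C(C)C)(C(C)C)C(C)C)c(OC)c2)[CH]C[O-])ccc1O[Si](C(C)C)(C(C)C)C(C)C.[Ti+4].[Cl-].[CH-]1C=CC=C1.[CH-]1C=CC=C1 | intermediate
14 | alpha-aryl vinyl radical (not isolated) | COc1cc([C]=C2CO[C@@H](c3ccc(O[Si](C(C)C)(C(C)C)C(C)C)c(OC)c3)[C@@H]2C[O-])ccc1O[Si](C(C)C)(C(C)C)C(C)C.[Ti+4].[Cl-].[CH-]1C=CC=C1.[CH-]1C=CC=C1 | intermediate
15 | Cp2Ti(Cl) alkoxide of 16 (not isolated) | COc1cc(/C=C2/CO[C@@H](c3ccc(O[Si](C(C)C)(C(C)C)C(C)C)c(OC)c3)[C@@H]2C[O-])ccc1O[Si](C(C)C)(C(C)C)C(C)C.[Ti+4].[Cl-].[CH-]1C=CC=C1.[CH-]1C=CC=C1 | intermediate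
16 | [(2R,3S,4E)-2-Ar-4-(Ar-methylidene)tetrahydrofuran-3-yl]methanol | COc1cc(/C=C2/CO[C@@H](c3ccc(O[Si](C(C)C)(C(C)C)C(C)C)c(OC)c3)[C@@H]2CO)ccc1O[Si](C(C)C)(C(C)C)C(C)C | intermediate
17 | 4-hydroxybenzoic acid | O=C(O)c1ccc(O)cc1 | starting material
18 | triisopropylsilyl 4-(triisopropylsilyloxy)benzoate | CC(C)[Si](C(C)C)(C(C)C)OC(=O)c1ccc(O[Si](C(C)C)(C(C)C)C(C)C)cc1 | intermediate
19 | potassium 4-(triisopropylsilyloxy)benzoate (not isolated) | [K+].[O-]C(=O)c1ccc(O[Si](C(C)C)(C(C)C)C(C)C)cc1 | intermediate
20 | 4-(triisopropylsilyloxy)benzoic acid | O=C(O)c1ccc(O[Si](C(C)C)(C(C)C)C(C)C)cc1 | intermediate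
21 | O-acylisourea from 20 and DCC (not isolated) | O=C(OC(=NC1CCCCC1)NC1CCCCC1)c1ccc(O[Si](C(C)C)(C(C)C)C(C)C)cc1 | intermediate
22 | tris-TIPS agastenol | COc1cc(/C=C2/CO[C@@H](c3ccc(O[Si](C(C)C)(C(C)C)C(C)C)c(OC)c3)[C@@H]2COC(=O)c2ccc(O[Si](C(C)C)(C(C)C)C(C)C)cc2)ccc1O[Si](C(C)C)(C(C)C)C(C)C | intermediate
23 | agastenol | COc1cc(/C=C2/CO[C@@H](c3ccc(O)c(OC)c3)[C@@H]2COC(=O)c2ccc(O)cc2)ccc1O | target

Total step count: 12
Longest linear sequence: 9 steps (1, 2, 3, 4, 6, 7, 8, 11, 12)

**Steps most likely to fail**

**1. Step 8.**
- What may go wrong: the C3 radical may be reduced by a second trivalent titanium centre, followed by loss of the titanoxy group (deoxygenation). The facial bias in the ring closure may be incomplete. The hydrogen transfer to the vinyl radical may leak to the C3 side and erode the alkene geometry.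
- Fallback: the same C3 radical is generated in a stannane chain, where no metal can intercept it.
- It sets out from 11. OsO4 (cat.)/NMO dihydroxylation of the vinyl group gives the diol F1 (both C3 epimers, again convergent).
- The primary hydroxyl is acylated selectively with one equivalent of acid 20 (DCC, cat. DMAP, low temperature) to the hydroxy ester F2.
- The secondary hydroxyl is converted with 1,1'-thiocarbonyldiimidazole into the thiocarbonylimidazolide F3.
- Slow addition of Bu3SnH/AIBN in hot toluene (Barton–McCombie-type radical generation) should trigger the same 5-exo-dig closure. The bulky, fast hydrogen donor reaches the vinyl radical from the C5 side.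
- The route is rejoined at 22.

**2. Step 3.**
- What may go wrong: the Lewis-acidic titanium alkoxide may ionise the electron-rich benzylic allylic alcohol, with racemisation, ether formation or allylic transposition. Epoxidation of an unsubstituted vinyl group may also be slow and poorly discriminating. The sense of the resolution is to be confirmed on 5 by Mosher ester analysis before material is carried on.
- Fallback: an enzymatic acyl-transfer resolution without any Lewis acid.
- It sets out from 4. Immobilised Candida antarctica lipase B with vinyl acetate in MTBE should acylate the (R)-enantiomer (aryl large, vinyl medium, Kazlauskas rule) to the (R)-acetate F4.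
- F4 is separated from the (S)-alcohol and cleaved with iBu2AlH in CH2Cl2 at −78 °C.
- The route is rejoined at 5.

**3. Step 7.**
- What may go wrong: the deactivated monosubstituted alkene may react sluggishly, so that oxidation of the electron-rich aryl alkyne and arenes competes. The new epoxide may also open under acid.
- Fallback: the epoxide is installed before the alkyne and the second arene are present.
- It sets out from 4. The Sharpless reaction with L-(+)-DIPT, stopped before half conversion, should turn the (R)-carbinol into the anti epoxy alcohol F5.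
- In parallel, and setting out from 10, Sonogashira coupling with propargyl alcohol gives the aryl propynol F6. An Appel reaction (CBr4, PPh3) then gives the aryl propargyl bromide F7.
- F5 is etherified with F7 (NaH, THF/DMSO, 0 °C). The bromide is present from the start so that alkylation outruns Payne rearrangement.
- The route is rejoined at 12 (as a single oxirane epimer), by-passing 5, 8 and 11.

**Further compounds**
F1 | step 8 | (S)-Ar–CH(OCH2C≡C–Ar)–CH(OH)–CH2OH, both carbinol epimers | COc1cc(C#CCO[C@@H](c2ccc(O[Si](C(C)C)(C(C)C)C(C)C)c(OC)c2)C(O)CO)ccc1O[Si](C(C)C)(C(C)C)C(C)C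
F2 | step 8 | primary 4-(triisopropylsilyloxy)benzoate of F1 | COc1cc(C#CCO[C@@H](c2ccc(O[Si](C(C)C)(C(C)C)C(C)C)c(OC)c2)C(O)COC(=O)c2ccc(O[Si](C(C)C)(C(C)C)C(C)C)cc2)ccc1O[Si](C(C)C)(C(C)C)C(C)C
F3 | step 8 | O-(imidazol-1-ylthiocarbonyl) derivative of F2 | COc1cc(C#CCO[C@@H](c2ccc(O[Si](C(C)C)(C(C)C)C(C)C)c(OC)c2)C(COC(=O)c2ccc(O[Si](C(C)C)(C(C)C)C(C)C)cc2)OC(=S)n2ccnc2)ccc1O[Si](C(C)C)(C(C)C)C(C)C
F4 | step 3 | (R)-1-Ar-prop-2-en-1-yl acetate | CC(=O)O[C@@H](c1ccc(O[Si](C(C)C)(C(C)C)C(C)C)c(OC)c1)C=C
F5 | step 7 | (S)-Ar[(R)-oxiran-2-yl]methanol | O[C@@H](c1ccc(O[Si](C(C)C)(C(C)C)C(C)C)c(OC)c1)[C@H]1CO1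
F6 | step 7 | 3-Ar-prop-2-yn-1-ol | COc1cc(C#CCO)ccc1O[Si](C(C)C)(C(C)C)C(C)C
F7 | step 7 | 3-Ar-prop-2-yn-1-yl bromide | COc1cc(C#CCBr)ccc1O[Si](C(C)C)(C(C)C)C(C)C
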